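**Retrosynthetic overview**

1. Locants used throughout: N1, C2 and C7 are the indoline N, C-2 and C-3 (C7 is the benzylic quaternary carbon). C6–C5 link C7 to N4. The pyrrolidine is N4–C3–C14–C15(OH)–C20. The cyclohexane is C2–C16(CO2Me)–C17–C20–C19–C18.
2. Enabling feature: C2, the spiro carbon shared by the indoline ring and the cyclohexane ring, is the β-carbon of the C16 ester and carries both N1 and C7. An alkynoate C2≡C16 can therefore take up the carbamate nitrogen and the arylacetate carbon at C2 (indoline ring) and pass the resulting C16 enolate to C17, held as an ester carbonyl on C20 (cyclohexane ring).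
3. Disconnections, last to first: C16–H by hydrogenation of a C16=C17 enoate; azocane bond N4–C5 by reductive amination of an aldehyde made from a C7 allyl group; the C17 oxygen removed through the enol triflate; then the key cascade, which forms N1–C2, C2–C7 and C16–C17 from arylacetate carbamate 5 and pyrrolidine ynoate 15.
4. Ynoate 15 comes from methyl N-Boc-3-oxoprolinate (allylation sets C20, ketone reduction sets C15, the allyl group is grown into the ynoate). Carbamate 5 comes from oxindole in three steps.
5. Ring order: pyrrolidine (purchased), then indoline and cyclohexane together (step 11), then azocane (step 15); C16 is set last (step 16).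

Key step: step 11

Remark: 5 is carried as the racemate because its only stereocentre becomes a planar enolate in step 11; the β-keto ester 18 is drawn as its enol.

**Route**

Step 1
Reactants: 1 oxindole (indolin-2-one)
Product: 2 methyl 2-oxoindoline-1-carboxylate
Conditions: (MeOCO)2O, DMAP (cat.), MeCN, 25 °C
Reagents that add atoms: dimethyl dicarbonate, COC(=O)OC(=O)OC
Why: DMAP-catalysed N-acylation (acyl transfer) turns the lactam into an imide, which is the activation needed for ring opening; no stereocentre is involved.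

Step 2
Reactants: 2 methyl 2-oxoindoline-1-carboxylate
Product: 3 methyl 2-[2-(methoxycarbonylamino)phenyl]acetate
Conditions: NaOMe (0.1 equiv), MeOH, 0 to 25 °C
Reagents that add atoms: methanol, CO
Why: Methanolysis of an N-acyl lactam (nucleophilic acyl substitution) should occur at the more electrophilic ring carbonyl with the carbamate nitrogen as leaving group, giving the open carbamate ester that a free aniline would not tolerate.

Step 3
Reactants: 3 methyl 2-[2-(methoxycarbonylamino)phenyl]acetate
Product: 5 methyl 2-[2-(methoxycarbonylamino)phenyl]pent-4-enoate (racemic), via dilithium dianion 4 (not isolated)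
Conditions: LiN(iPr)2 (2.1 equiv), THF, −78 °C; then allyl bromide (1.0 equiv), −78 °C; H2O quench at −78 °C
Reagents that add atoms: allyl bromide, C=CCBr
Why: Dianion alkylation: the ester enolate carbon of 4 is far more nucleophilic than the carbamate nitrogen anion, so one equivalent of allyl bromide should alkylate carbon only, and the cold quench prevents reclosure to the N-acyl oxindole; the new centre is racemic and is erased in step 11.

Step 4
Reactants: 6 1-tert-butyl 2-methyl 3-oxopyrrolidine-1,2-dicarboxylate
Product: 7 1-tert-butyl 2-methyl (2S)-3-oxo-2-(prop-2-enyl)pyrrolidine-1,2-dicarboxylate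
Conditions: allyl acetate, [Pd(C3H5)Cl]2 (1 mol%), the enantiomer of N,N'-(cyclohexane-1,2-diyl)bis[2-(diphenylphosphino)benzamide] that delivers the 2S product (3 mol%), tetramethylguanidine, toluene, 0 °C
Reagents that add atoms: allyl acetate, C=CCOC(C)=O
Why: Palladium-catalysed asymmetric allylic alkylation (Tsuji–Trost) of a β-keto ester: the chiral diphosphine pocket around the π-allyl palladium complex differentiates the enolate faces and sets the quaternary centre C20.

Step 5
Reactants: 7 1-tert-butyl 2-methyl (2S)-3-oxo-2-(prop-2-enyl)pyrrolidine-1,2-dicarboxylate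
Product: 8 1-tert-butyl 2-methyl (2S,3R)-3-hydroxy-2-(prop-2-enyl)pyrrolidine-1,2-dicarboxylate
Conditions: (S)-2-methyl-CBS-oxazaborolidine (20 mol%), catecholborane, toluene, −78 °C
Reagents that add atoms: none
Why: Corey–Bakshi–Shibata reduction under reagent control distinguishes the quaternary C20 side from the CH2 side of the ketone and should give the 3R alcohol (C15) with the hydroxyl cis to the ester, while catecholborane leaves the alkene alone at this temperature.

Step 6
Reactants: 8 1-tert-butyl 2-methyl (2S,3R)-3-hydroxy-2-(prop-2-enyl)pyrrolidine-1,2-dicarboxylate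
Product: 9 1-tert-butyl 2-methyl (2S,3R)-2-(prop-2-enyl)-3-(triethylsilyloxy)pyrrolidine-1,2-dicarboxylate
Conditions: Et3SiOTf, 2,6-lutidine, CH2Cl2, −78 to 0 °C
Reagents that add atoms: triethylsilyl trifluoromethanesulfonate, CC[Si](CC)(CC)OS(=O)(=O)C(F)(F)F
Why: Silylation of the hindered secondary alcohol with the silyl triflate blocks retro-aldol opening of the β-hydroxy ester in the later basic steps, and the ether is removed by acid in step 15.

Step 7
Reactants: 9 1-tert-butyl 2-methyl (2S,3R)-2-(prop-2-enyl)-3-(triethylsilyloxy)pyrrolidine-1,2-dicarboxylate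
Product: 11 1-tert-butyl 2-methyl (2S,3R)-2-(3-hydroxypropyl)-3-(triethylsilyloxy)pyrrolidine-1,2-dicarboxylate, via B-alkyl-9-borabicyclononane adduct 10 (not isolated)
Conditions: 9-BBN, THF, 0 to 25 °C; then NaOH, H2O2, 0 °C
Reagents that add atoms: hydrogen peroxide, OO
Why: Anti-Markovnikov hydroboration of the terminal alkene with the bulky borane followed by oxidation with retention (hydroboration–oxidation) should give the primary alcohol.

Step 8
Reactants: 11 1-tert-butyl 2-methyl (2S,3R)-2-(3-hydroxypropyl)-3-(triethylsilyloxy)pyrrolidine-1,2-dicarboxylate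
Product: 12 1-tert-butyl 2-methyl (2S,3R)-2-(3-oxopropyl)-3-(triethylsilyloxy)pyrrolidine-1,2-dicarboxylate
Conditions: Dess–Martin periodinane, CH2Cl2, 25 °C
Reagents that add atoms: none
Why: Dess–Martin oxidation takes the primary alcohol to the aldehyde under near-neutral conditions that spare the silyl ether and the carbamate.

Step 9
Reactants: 12 1-tert-butyl 2-methyl (2S,3R)-2-(3-oxopropyl)-3-(triethylsilyloxy)pyrrolidine-1,2-dicarboxylate
Product: 13 1-tert-butyl 2-methyl (2S,3R)-2-(but-3-ynyl)-3-(triethylsilyloxy)pyrrolidine-1,2-dicarboxylate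
Conditions: dimethyl (1-diazo-2-oxopropyl)phosphonate, K2CO3, MeOH, 0 to 25 °C
Reagents that add atoms: dimethyl (1-diazo-2-oxopropyl)phosphonate, COP(=O)(OC)C(=[N+]=[N-])C(C)=O
Why: Seyferth–Gilbert homologation with the Ohira–Bestmann reagent converts the aldehyde into the terminal alkyne under mild carbonate conditions.

Step 10
Reactants: 13 1-tert-butyl 2-methyl (2S,3R)-2-(but-3-ynyl)-3-(triethylsilyloxy)pyrrolidine-1,2-dicarboxylate
Product: 15 1-tert-butyl 2-methyl (2S,3R)-2-(5-methoxy-5-oxopent-3-ynyl)-3-(triethylsilyloxy)pyrrolidine-1,2-dicarboxylate, via lithium acetylide 14 (not isolated)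
Conditions: LiN(iPr)2, THF, −78 °C; then ClCO2Me, −78 °C
Reagents that add atoms: methyl chloroformate, COC(=O)Cl
Why: Deprotonation of the terminal alkyne and C-acylation of the lithium acetylide with the chloroformate should give the alkynoate, since the C20 ester has no α-hydrogen and is too hindered for the amide base to attack.

Step 11
Reactants: 5 methyl 2-[2-(methoxycarbonylamino)phenyl]pent-4-enoate (racemic); 15 1-tert-butyl 2-methyl (2S,3R)-2-(5-methoxy-5-oxopent-3-ynyl)-3-(triethylsilyloxy)pyrrolidine-1,2-dicarboxylate
Product: 18 spirocyclic β-keto ester (enol form), via enamide acrylate 16 (not isolated), via potassium ester enolate 17 (not isolated)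
Conditions: 5 (1.1 equiv), KN(SiMe3)2 (1.2 equiv), 18-crown-6, THF, −78 °C; then 15, −78 to 25 °C; AcOH
Reagents that add atoms: none
Why: Proposed new method: the potassium carbamate of 5 adds to the ynoate β-carbon C2 of 15, the allenolate is protonated at C16 by the benzylic C7–H, the ester-stabilised C7 carbanion of enamide acrylate 16 adds back to C2 to give ester enolate 17, and 17 acylates on the C20 methyl ester (Dieckmann), where loss of methoxide and deprotonation of the β-keto ester make the cascade irreversible; the other order (Dieckmann through the γ-deprotonated dienolate of 16, then Michael addition to the alkylidene β-keto ester) ends at the same enolate. The closest known reaction types are the double Michael (4+1) annulation of ortho-amino arylacetate dinucleophiles with alkynoates to 2-substituted indolines and the Michael–Dieckmann (Michael–Claisen) annulation. The indoline closes in the 5-exo-trig mode and the carbocycle in the 6-exo-trig acyl-substitution mode. C2 and its relation to C20 are set in a chair-like ring closure that keeps both planar N-acyl nitrogens (N1–CO2Me and N4–Boc) equatorial, because an axial one would push its carbamate carbon into the syn-axial C–H bonds; this places C7 axial and cis to N4, and the reversible Michael step lets the mismatched C2 epimer return (Curtin–Hammett). C7 is set in an open, non-chelated transition state (potassium held by 18-crown-6) in which the C7 ester enolate turns away from the acceptor ester, so the allyl group lies on the C16 side. The step needs attack of nitrogen and carbon at the ynoate β-carbon in preference to 1,2-addition and a single irreversible exit, which the soft stabilised anions and the β-keto ester enolate as the only thermodynamic sink should secure; C16 is trigonal in 18 and is set in step 16.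

Step 12
Reactants: 18 spirocyclic β-keto ester (enol form)
Product: 19 enol triflate of 18
Conditions: Tf2O, iPr2NEt, CH2Cl2, −78 °C
Reagents that add atoms: trifluoromethanesulfonic anhydride, O=S(=O)(OS(=O)(=O)C(F)(F)F)C(F)(F)F
Why: O-sulfonylation of the enol of the β-keto ester (enol triflate formation) activates the C17 oxygen for removal.

Step 13
Reactants: 19 enol triflate of 18
Product: 20 spirocyclic enoate (C16=C17)
Conditions: Pd(OAc)2 (5 mol%), PPh3, HCO2H, Et3N, DMF, 60 °C
Reagents that add atoms: none
Why: Palladium-catalysed formate reduction of the enol triflate (oxidative addition to zerovalent palladium, decarboxylation of formate to the hydride, reductive elimination) replaces the C17 oxygen by hydrogen and should leave the terminal alkene untouched.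

Step 14
Reactants: 20 spirocyclic enoate (C16=C17)
Product: 22 aldehyde (C5), via ozonide 21 (not isolated)
Conditions: O3 (1.0 equiv, Sudan Red 7B end point), CH2Cl2, −78 °C; then PPh3, −78 to 25 °C
Reagents that add atoms: ozone, [O-][O+]=O
Why: Ozonolysis with reductive work-up is expected to be chemoselective because the electron-rich terminal alkene reacts far faster than the hindered, electron-poor enoate and the acylated aniline ring.

Step 15
Reactants: 22 aldehyde (C5)
Product: 25 16,17-didehydro target (azocane closed), via amino aldehyde 23 (not isolated), via cyclic iminium trifluoroacetate 24 (not isolated)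
Conditions: TFA–H2O–CH2Cl2, 0 to 25 °C; concentrate; then NaBH(OAc)3, ClCH2CH2Cl (0.005 M), 25 °C
Reagents that add atoms: none
Why: Acid removes the Boc and triethylsilyl groups, the secondary amine N4 condenses with the aldehyde C5 inside the molecule (eight-membered ring, possible only because C7 and N4 are cis on the carbocycle), and the iminium ion is reduced (intramolecular reductive amination).

Step 16
Reactants: 25 16,17-didehydro target (azocane closed)
Product: 26 CNP0144467.2 (target)
Conditions: H2 (50 bar), Pd/C, MeOH–AcOH, 25 to 50 °C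
Reagents that add atoms: none
Why: Heterogeneous catalytic hydrogenation should add both hydrogens syn to the face of the C16=C17 bond that is turned toward the two-carbon C18–C19 bridge, because the four-atom azocane bridge (C6 lies over C16) shields the other face; this sets C16 with the ester on the azocane side, and the acid keeps N4 protonated so that it cannot anchor the catalyst.

**Compound list**

1 | oxindole (indolin-2-one) | O=C1Cc2ccccc2N1 | starting material
2 | methyl 2-oxoindoline-1-carboxylate | COC(=O)N1C(=O)Cc2ccccc21 | intermediate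
3 | methyl 2-[2-(methoxycarbonylamino)phenyl]acetate | COC(=O)Cc1ccccc1NC(=O)OC | intermediate
4 | dilithium dianion of 3 (N-lithio carbamate, lithium ester enolate) | [Li+].[Li+].COC([O-])=Cc1ccccc1[N-]C(=O)OC | intermediate (not isolated)
5 | methyl 2-[2-(methoxycarbonylamino)phenyl]pent-4-enoate, racemic | COC(=O)C(CC=C)c1ccccc1NC(=O)OC | intermediate
6 | 1-tert-butyl 2-methyl 3-oxopyrrolidine-1,2-dicarboxylate | COC(=O)C1C(=O)CCN1C(=O)OC(C)(C)C | starting material
7 | 1-tert-butyl 2-methyl (2S)-3-oxo-2-(prop-2-enyl)pyrrolidine-1,2-dicarboxylate | C=CC[C@]1(C(=O)OC)N(C(=O)OC(C)(C)C)CCC1=O | intermediate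
8 | 1-tert-butyl 2-methyl (2S,3R)-3-hydroxy-2-(prop-2-enyl)pyrrolidine-1,2-dicarboxylate, hydroxyl cis to the ester | C=CC[C@]1(C(=O)OC)N(C(=O)OC(C)(C)C)CC[C@H]1O | intermediate
9 | 1-tert-butyl 2-methyl (2S,3R)-2-(prop-2-enyl)-3-(triethylsilyloxy)pyrrolidine-1,2-dicarboxylate | C=CC[C@]1(C(=O)OC)N(C(=O)OC(C)(C)C)CC[C@H]1O[Si](CC)(CC)CC | intermediate
10 | B-alkyl-9-borabicyclo[3.3.1]nonane adduct of 9 | C1CC2CCCC(C1)B2CCC[C@]1(C(=O)OC)N(C(=O)OC(C)(C)C)CC[C@H]1O[Si](CC)(CC)CC | intermediate (not isolated)
11 | 1-tert-butyl 2-methyl (2S,3R)-2-(3-hydroxypropyl)-3-(triethylsilyloxy)pyrrolidine-1,2-dicarboxylate | OCCC[C@]1(C(=O)OC)N(C(=O)OC(C)(C)C)CC[C@H]1O[Si](CC)(CC)CC | intermediate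
12 | 1-tert-butyl 2-methyl (2S,3R)-2-(3-oxopropyl)-3-(triethylsilyloxy)pyrrolidine-1,2-dicarboxylate | O=CCC[C@]1(C(=O)OC)N(C(=O)OC(C)(C)C)CC[C@H]1O[Si](CC)(CC)CC | intermediate
13 | 1-tert-butyl 2-methyl (2S,3R)-2-(but-3-ynyl)-3-(triethylsilyloxy)pyrrolidine-1,2-dicarboxylate | C#CCC[C@]1(C(=O)OC)N(C(=O)OC(C)(C)C)CC[C@H]1O[Si](CC)(CC)CC | intermediate
14 | lithium acetylide of 13 | [Li]C#CCC[C@]1(C(=O)OC)N(C(=O)OC(C)(C)C)CC[C@H]1O[Si](CC)(CC)CC | intermediate (not isolated)
15 | 1-tert-butyl 2-methyl (2S,3R)-2-(5-methoxy-5-oxopent-3-ynyl)-3-(triethylsilyloxy)pyrrolidine-1,2-dicarboxylate | COC(=O)C#CCC[C@]1(C(=O)OC)N(C(=O)OC(C)(C)C)CC[C@H]1O[Si](CC)(CC)CC | intermediate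
16 | enamide acrylate: N1–C2 adduct of 5 and 15, N-aryl-N-(methoxycarbonyl) β-amino acrylate, E/Z and benzylic epimers | COC(=O)C=C(CC[C@]1(C(=O)OC)N(C(=O)OC(C)(C)C)CC[C@H]1O[Si](CC)(CC)CC)N(C(=O)OC)c1ccccc1C(CC=C)C(=O)OC | intermediate (not isolated)
17 | potassium ester enolate of the 2,2,3,3-tetrasubstituted indoline (Michael adduct; C2–C7 bond formed, carbocycle still open) | [K+].COC([O-])=C[C@@]1(CC[C@]2(C(=O)OC)N(C(=O)OC(C)(C)C)CC[C@H]2O[Si](CC)(CC)CC)N(C(=O)OC)c2ccccc2[C@@]1(C(=O)OC)CC=C | intermediate (not isolated)
18 | spirocyclic β-keto ester, enol form: indoline and cyclohexene closed, C17 enol, C7 (allyl, CO2Me) cis to N4, allyl on the C16 side, N4-Boc, C15 triethylsilyl ether | COC(=O)C1=C(O)[C@@]2(CC[C@@]13N(C(=O)OC)c1ccccc1[C@@]3(C(=O)OC)CC=C)N(C(=O)OC(C)(C)C)CC[C@H]2O[Si](CC)(CC)CC | intermediate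
19 | enol triflate of 18 (triflate on C17) | COC(=O)C1=C(OS(=O)(=O)C(F)(F)F)[C@@]2(CC[C@@]13N(C(=O)OC)c1ccccc1[C@@]3(C(=O)OC)CC=C)N(C(=O)OC(C)(C)C)CC[C@H]2O[Si](CC)(CC)CC | intermediate
20 | spirocyclic enoate (C16=C17, C17–H) | COC(=O)C1=C[C@@]2(CC[C@@]13N(C(=O)OC)c1ccccc1[C@@]3(C(=O)OC)CC=C)N(C(=O)OC(C)(C)C)CC[C@H]2O[Si](CC)(CC)CC | intermediate
21 | ozonide (1,2,4-trioxolane) of the allyl group of 20 | COC(=O)C1=C[C@@]2(CC[C@@]13N(C(=O)OC)c1ccccc1[C@@]3(C(=O)OC)CC1OCOO1)N(C(=O)OC(C)(C)C)CC[C@H]2O[Si](CC)(CC)CC | intermediate (not isolated)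
22 | aldehyde (C7–CH2–CHO) | COC(=O)C1=C[C@@]2(CC[C@@]13N(C(=O)OC)c1ccccc1[C@@]3(C(=O)OC)CC=O)N(C(=O)OC(C)(C)C)CC[C@H]2O[Si](CC)(CC)CC | intermediate
23 | amino aldehyde (N4–H, C15–OH free; present as trifluoroacetate, free base drawn) | COC(=O)C1=C[C@@]2(CC[C@@]13N(C(=O)OC)c1ccccc1[C@@]3(C(=O)OC)CC=O)NCC[C@H]2O | intermediate (not isolated)
24 | cyclic iminium trifluoroacetate (N4=C5 in the azocane) | COC(=O)C1=C[C@@]23CC[C@@]14N(C(=O)OC)c1ccccc1[C@@]4(C(=O)OC)CC=[N+]2CC[C@H]3O.[O-]C(=O)C(F)(F)F | intermediate (not isolated)
25 | 16,17-didehydro target (all rings closed, C16=C17) | COC(=O)C1=C[C@@]23CC[C@@]14N(C(=O)OC)c1ccccc1[C@@]4(C(=O)OC)CCN2CC[C@H]3O | intermediate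
26 | CNP0144467.2 (2R, 7S, 15R, 16R, 20R in the locants above) | COC(=O)[C@@H]1C[C@@]23CC[C@@]14N(C(=O)OC)c1ccccc1[C@@]4(C(=O)OC)CCN2CC[C@H]3O | target

**Step count and risks**

Total step count: 16. Longest linear sequence: 13 steps (steps 4 to 16, from 6); fragment 5 is made in 3 steps (steps 1 to 3).

Steps most likely to fail:

Step 11 (proposed new method). The cascade may stop before the Dieckmann closure through premature protonation, or the arylacetate anion may be diverted by reclosure to an N-acyl oxindole enolate. The vicinal quaternary C2–C7 bond may also form with poor facial selectivity at C7 or at C2 relative to C20. Fallback with known chemistry, setting out from 5 and 15: Cs2CO3 (0.2 equiv) in MeCN at 25 °C adds the carbamate N–H across the alkynoate (base-mediated hydroamidation) and gives enamide acrylate 16 as an isolated compound. NaOMe in MeOH–THF then closes the carbocycle by Dieckmann condensation through the γ-deprotonated dienolate and gives the cyclic alkylidene β-keto ester F1. DBU in MeCN brings about the intramolecular Michael addition of the arylacetate carbon to the doubly activated alkene of F1, by axial attack on the half-chair that keeps N4–Boc equatorial, and the sequence comes back to the route at 18.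

Step 15. Intermolecular iminium formation and oligomerisation may outrun closure of the eight-membered ring, and the aldehyde may be reduced before it condenses. Fallback, setting out from 22: NaBH4 in MeOH at 0 °C reduces the aldehyde to the primary alcohol F2, and MsCl with Et3N gives the mesylate F3. TFA–H2O removes the Boc and silyl groups to give the amino mesylate F4 (as its trifluoroacetate). K2CO3 and NaI in MeCN at high dilution (60 °C) close the azocane by intramolecular N-alkylation, and the sequence comes back to the route at 25.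

Step 16. Hydrogen may be delivered to the wrong face if the catalyst is anchored by N4 or the C15 hydroxyl, or the shielded trisubstituted alkene may not be reduced at all. Fallback, setting out from 20, sets C16 before the cage is closed and under thermodynamic control. Conjugate reduction with [(Ph3P)CuH]6 and t-BuOH in toluene, then equilibration with catalytic NaOMe in MeOH, should give the saturated ester F5 with the C16 ester equatorial (cis to C7) in the chair that keeps both N-acyl nitrogens equatorial. Ozonolysis as in step 14 (through the ozonide F6) gives the aldehyde F7, and the conditions of step 15 (through the amino aldehyde F8 and the iminium trifluoroacetate F9) lead back to the route at 26.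

Further compounds
F1 | step 11 | cyclic alkylidene β-keto ester (carbocycle closed, C2=C16, C17 ketone, indoline still open) | COC(=O)C1=C(N(C(=O)OC)c2ccccc2C(CC=C)C(=O)OC)CC[C@]2(C1=O)N(C(=O)OC(C)(C)C)CC[C@H]2O[Si](CC)(CC)CC
F2 | step 15 | primary alcohol from 22 (C7–CH2–CH2OH) | COC(=O)C1=C[C@@]2(CC[C@@]13N(C(=O)OC)c1ccccc1[C@@]3(C(=O)OC)CCO)N(C(=O)OC(C)(C)C)CC[C@H]2O[Si](CC)(CC)CC
F3 | step 15 | mesylate of F2 | COC(=O)C1=C[C@@]2(CC[C@@]13N(C(=O)OC)c1ccccc1[C@@]3(C(=O)OC)CCOS(C)(=O)=O)N(C(=O)OC(C)(C)C)CC[C@H]2O[Si](CC)(CC)CC
F4 | step 15 | amino mesylate (N4–H and C15–OH free; free base drawn) | COC(=O)C1=C[C@@]2(CC[C@@]13N(C(=O)OC)c1ccccc1[C@@]3(C(=O)OC)CCOS(C)(=O)=O)NCC[C@H]2O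
F5 | step 16 | saturated ester, carbocycle reduced before azocane closure (C16 R, allyl, N4-Boc, silyl ether) | COC(=O)[C@@H]1C[C@@]2(CC[C@@]13N(C(=O)OC)c1ccccc1[C@@]3(C(=O)OC)CC=C)N(C(=O)OC(C)(C)C)CC[C@H]2O[Si](CC)(CC)CC
F6 | step 16 | ozonide of F5 | COC(=O)[C@@H]1C[C@@]2(CC[C@@]13N(C(=O)OC)c1ccccc1[C@@]3(C(=O)OC)CC1OCOO1)N(C(=O)OC(C)(C)C)CC[C@H]2O[Si](CC)(CC)CC
F7 | step 16 | saturated aldehyde | COC(=O)[C@@H]1C[C@@]2(CC[C@@]13N(C(=O)OC)c1ccccc1[C@@]3(C(=O)OC)CC=O)N(C(=O)OC(C)(C)C)CC[C@H]2O[Si](CC)(CC)CC
F8 | step 16 | saturated amino aldehyde (free base drawn) | COC(=O)[C@@H]1C[C@@]2(CC[C@@]13N(C(=O)OC)c1ccccc1[C@@]3(C(=O)OC)CC=O)NCC[C@H]2O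
F9 | step 16 | saturated cyclic iminium trifluoroacetate | COC(=O)[C@@H]1C[C@@]23CC[C@@]14N(C(=O)OC)c1ccccc1[C@@]4(C(=O)OC)CC=[N+]2CC[C@H]3O.[O-]C(=O)C(F)(F)F
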